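**Assumption:** guaiane numbering is used throughout (C1/C5 ring fusion, C3 ketone, C4=C5, C7 bears C11, C8 bears O, C10 bears C14). The SMILES decodes as (1R,7S,8R,10S) with a Z (angelate) ester. H‑1, C‑14, O‑8 and C‑11 all lie on one face, called β below.

## Retrosynthetic overview
1. Torilin ⇒ torilolone (8,11‑diol). The secondary OH is angeloylated first and the tertiary OH acetylated last.
2. C10 and C1 ⇒ guaia‑1(10),4‑dien‑3‑one. H2 is delivered from the α face because the β face is capped by a cis‑fused t‑Bu2Si ring. C1 (γ to the enone) is then equilibrated.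
3. Key step: rings A (5) and B (7) form together from an acyclic allenyne plus CO by a Rh(I) allenic Pauson–Khand [2+2+1], making C1–C5, C2–C3 and C3–C4. This replaces the usual chiral‑pool ring plus stepwise 1,4‑diketone aldol annulation.
4. Acyclic C7/C8 ⇒ one Evans syn‑aldol. C11 ⇒ ester plus 2 MeMgBr.
5. Fragments: a β‑allenal (Johnson–Claisen of but‑2‑yn‑1‑ol, then DIBAL) and a hex‑4‑ynoyl oxazolidinone.

## Route

**Step 1**
Reactants: 1 but‑2‑yn‑1‑ol; 2 triethyl orthoacetate
Product: 3 ethyl 3‑methylpenta‑3,4‑dienoate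
Conditions: 2 (5 equiv, neat), EtCO2H (cat.), 140 °C, distil off EtOH
Reagents that add atoms: triethyl orthoacetate, CC(OCC)(OCC)OCC
Why: In this Johnson orthoester Claisen rearrangement, the propargyl ketene acetal shifts [3,3] onto the CH3‑bearing alkyne carbon, giving the 1,1‑disubstituted allene (future C10=C1=C2 with C14) plus C9–C8; no stereocentre is formed.

**Step 2**
Reactants: 3 ethyl 3‑methylpenta‑3,4‑dienoate
Product: 4 3‑methylpenta‑3,4‑dienal
Conditions: DIBAL‑H (1.05 equiv), CH2Cl2, –78 °C; Rochelle work‑up; used at once as a cold solution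
Reagents that add atoms: none
Why: Partial ester reduction stops at the stable tetrahedral aluminate at –78 °C, and the allene is inert to DIBAL at this temperature.

**Step 3**
Reactants: 5 hex‑4‑ynoic acid; 6 (S)‑4‑benzyloxazolidin‑2‑one
Product: 7 (S)‑4‑benzyl‑3‑(hex‑4‑ynoyl)oxazolidin‑2‑one
Conditions: PivCl, Et3N, THF, –20 °C; then 6, LiCl, –20 °C → rt
Reagents that add atoms: (S)‑4‑benzyloxazolidin‑2‑one, O=C1N[C@@H](Cc2ccccc2)CO1
Why: Mixed‑anhydride N‑acylation installs the auxiliary, and the auxiliary stereocentre is untouched.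

**Step 4**
Reactants: 7 imide; 4 3‑methylpenta‑3,4‑dienal
Product: 8 (S)‑4‑benzyl‑3‑[(2S,3R)‑2‑(but‑2‑yn‑1‑yl)‑3‑hydroxy‑5‑methylhepta‑5,6‑dienoyl]oxazolidin‑2‑one
Conditions: n‑Bu2BOTf, i‑Pr2NEt, CH2Cl2, 0 → –78 °C; add 4; –78 → 0 °C; pH 7 buffer/MeOH/H2O2
Reagents that add atoms: none
Why: In the Evans boron syn‑aldol, the Z‑boron enolate reacts through a Zimmerman–Traxler chair on the face opposite the benzyl group, setting C7 (S) and C8 (R) together; this syn relationship becomes cis on ring B.

**Step 5**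
Reactants: 8 aldol adduct
Product: 9 methyl (2S,3R)‑2‑(but‑2‑yn‑1‑yl)‑3‑hydroxy‑5‑methylhepta‑5,6‑dienoate
Conditions: MeOMgBr (from MeMgBr and MeOH), MeOH/CH2Cl2, 0 °C; 6 is recovered
Reagents that add atoms: methanol, CO
Why: Magnesium‑chelated transesterification attacks the exocyclic imide carbonyl and is mild enough to avoid retro‑aldol or C7 epimerisation.

**Step 6**
Reactants: 9 hydroxy ester
Product: 10 (3S,4R)‑3‑(but‑2‑yn‑1‑yl)‑2,6‑dimethylocta‑6,7‑diene‑2,4‑diol
Conditions: MeMgBr (5 equiv), Et2O/THF, 0 °C → rt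
Reagents that add atoms: methylmagnesium bromide, C[Mg]Br (two CH3)
Why: Double Grignard addition to the ester builds the C11 carbinol (C12, C13); the internal alkyne and the allene are inert, and C7/C8 are unchanged.

**Step 7**
Reactants: 10 diol
Product: 11 (5S,6R)‑5‑(but‑2‑yn‑1‑yl)‑2,2‑di‑tert‑butyl‑4,4‑dimethyl‑6‑(2‑methylbuta‑2,3‑dien‑1‑yl)‑1,3,2‑dioxasilinane
Conditions: t‑Bu2Si(OTf)2, 2,6‑lutidine, CH2Cl2, 0 °C → rt
Reagents that add atoms: di‑tert‑butylsilyl bis(triflate), CC(C)(C)[Si](OS(=O)(=O)C(F)(F)F)(OS(=O)(=O)C(F)(F)F)C(C)(C)C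
Why: Cyclic silylene protection of the 1,3‑diol holds the C6 and C9 arms gauche, which templates the 7‑ring closure, and later blocks the β face.

**Step 8 (key step)**
Reactants: 11 allenyne
Product: 12 (7S,8R)‑8,11‑O,O‑(di‑tert‑butylsilanediyl)‑8,11‑dihydroxyguaia‑1(10),4‑dien‑3‑one
Conditions: [Rh(CO)2Cl]2 (10 mol %), CO (1 atm), toluene (0.01 M), 110 °C
Reagents that add atoms: carbon monoxide, [C-]#[O+]
Why: In the Rh(I) allenic Pauson–Khand [2+2+1], Rh couples the alkyne with the distal allene π‑bond (C5–C1) and CO insertion closes C2–C3–C4, so the 2‑methylcyclopentenone and the seven‑membered ring form in one step with C1=C10 retained; no stereocentre is created or disturbed.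

**Step 9**
Reactants: 12 dienone
Product: 13 (1S,7S,8R,10S)‑silylene‑protected 8,11‑dihydroxyguai‑4‑en‑3‑one (1αH,10αH; C14 β)
Conditions: H2 (3 atm), 10 % Pd/C, EtOAc, rt; stop after 1 equiv H2
Reagents that add atoms: none
Why: Heterogeneous syn‑hydrogenation reduces the more electron‑rich γ,δ‑alkene of the linear dienone from the α face, because the pseudoaxial C8–O bond and the t‑Bu2Si ring cover the β face; this pushes C14 onto the β face (10S), and the tetrasubstituted enone is spared.

**Step 10**
Reactants: 13 1‑epi enone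
Product: 14 (1R,7S,8R,10S)‑silylene‑protected 8,11‑dihydroxyguai‑4‑en‑3‑one (1βH)
Conditions: DBU, MeCN, 60 °C; separate and recycle residual 13
Reagents that add atoms: none
Why: Base‑mediated γ‑epimerisation through the extended dienolate places C2 and C14 trans across C1–C10 under thermodynamic control (1βH); C7, C8 and C10 have no acidifying group and cannot scramble.

**Step 11**
Reactants: 14
Product: 15 torilolone, (1R,7S,8R,10S)‑8,11‑dihydroxyguai‑4‑en‑3‑one
Conditions: HF·pyridine, THF, 0 °C → rt
Reagents that add atoms: none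
Why: Fluoride cleaves the silylene under near‑neutral conditions, so the tertiary alcohol is not dehydrated and C1 is not disturbed.

**Step 12**
Reactants: 15 torilolone; 16 angelic acid [(Z)‑2‑methylbut‑2‑enoic acid]
Product: 17 8‑O‑angeloyltorilolone
Conditions: 16, 2,4,6‑trichlorobenzoyl chloride, Et3N, toluene, rt; then 15, 80 °C (no DMAP)
Reagents that add atoms: angelic acid, C/C=C(/C)C(=O)O
Why: Yamaguchi‑type mixed‑anhydride esterification acylates only the secondary C8‑OH, the tertiary C11‑OH being too hindered; omitting a nucleophilic catalyst avoids Z→E (tiglate) isomerisation, and C8 configuration is retained.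

**Step 13**
Reactants: 17
Product: 18 torilin
Conditions: Ac2O (5 equiv), Sc(OTf)3 (5 mol %), MeCN, –20 → 0 °C
Reagents that add atoms: acetic anhydride, CC(=O)OC(C)=O
Why: Lewis‑acid‑catalysed acetylation works on tertiary alcohols at low temperature, which limits E1 loss of the C11 oxygen and leaves the angelate and enone intact.

## Compound list
1 | but‑2‑yn‑1‑ol | CC#CCO | starting material
2 | triethyl orthoacetate | CC(OCC)(OCC)OCC | starting material
3 | ethyl 3‑methylpenta‑3,4‑dienoate | CCOC(=O)CC(C)=C=C | intermediate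
4 | 3‑methylpenta‑3,4‑dienal | O=CCC(C)=C=C | intermediate
5 | hex‑4‑ynoic acid | CC#CCCC(=O)O | starting material
6 | (S)‑4‑benzyloxazolidin‑2‑one | O=C1N[C@@H](Cc2ccccc2)CO1 | starting material
7 | (S)‑4‑benzyl‑3‑(hex‑4‑ynoyl)oxazolidin‑2‑one | CC#CCCC(=O)N1C(=O)OC[C@@H]1Cc1ccccc1 | intermediate
8 | Evans syn‑aldol adduct (7S,8R) | O[C@@H]([C@H](CC#CC)C(=O)N1C(=O)OC[C@@H]1Cc1ccccc1)CC(C)=C=C | intermediate
9 | methyl (2S,3R)‑2‑(but‑2‑ynyl)‑3‑hydroxy‑5‑methylhepta‑5,6‑dienoate | O[C@@H]([C@H](CC#CC)C(=O)OC)CC(C)=C=C | intermediate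
10 | (3S,4R)‑3‑(but‑2‑ynyl)‑2,6‑dimethylocta‑6,7‑diene‑2,4‑diol | O[C@@H]([C@H](CC#CC)C(C)(C)O)CC(C)=C=C | intermediate
11 | di‑tert‑butylsilylene allenyne (5S,6R) | O1[C@@H]([C@H](CC#CC)C(C)(C)O[Si]1(C(C)(C)C)C(C)(C)C)CC(C)=C=C | intermediate
12 | silylene‑protected guaia‑1(10),4‑dien‑3‑one (7S,8R) | O1[C@@H]2CC(C)=C3CC(=O)C(C)=C3C[C@@H]2C(C)(C)O[Si]1(C(C)(C)C)C(C)(C)C | intermediate
13 | silylene‑protected 1‑epi‑torilolone (1S,7S,8R,10S) | O1[C@@H]2C[C@H](C)[C@@H]3CC(=O)C(C)=C3C[C@@H]2C(C)(C)O[Si]1(C(C)(C)C)C(C)(C)C | intermediate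
14 | silylene‑protected torilolone (1R,7S,8R,10S) | O1[C@@H]2C[C@H](C)[C@H]3CC(=O)C(C)=C3C[C@@H]2C(C)(C)O[Si]1(C(C)(C)C)C(C)(C)C | intermediate
15 | torilolone | O[C@@H]1C[C@H](C)[C@H]2CC(=O)C(C)=C2C[C@@H]1C(C)(C)O | intermediate
16 | angelic acid | C/C=C(/C)C(=O)O | starting material
17 | 8‑O‑angeloyltorilolone | C/C=C(/C)C(=O)O[C@@H]1C[C@H](C)[C@H]2CC(=O)C(C)=C2C[C@@H]1C(C)(C)O | intermediate
18 | torilin | C/C=C(/C)C(=O)O[C@@H]1C[C@H](C)[C@H]2CC(=O)C(C)=C2C[C@@H]1C(C)(C)OC(C)=O | target

## Step count and risks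
Total steps: 13. Longest linear sequence: 12 (steps 1, 2, 4–13).

**Steps most likely to fail**
- **Step 8, allenic Pauson–Khand to the 5‑7 dienone.**
  - Risks: seven‑ring closure may be slow, and Rh Alder‑ene cycloisomerisation to a cross‑conjugated triene can compete.
  - Fallback: build the rings one at a time. Run the aldol with a 3‑(PMB‑oxy)propanoyl imide and convert C6 to an iodide. Add its organolithium to 3‑ethoxy‑2‑methylcyclopent‑2‑enone (Stork–Danheiser) to install ring A. Then close ring B by intramolecular vinylogous aldol condensation of C1 onto a C10 methyl ketone, which reaches the same dienone 12.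
- **Step 9, chemo‑ and face‑selective reduction of the tetrasubstituted C1=C10.**
  - Risks: slow reaction, over‑reduction of the enone, or β‑face delivery.
  - Fallback: avoid the tetrasubstituted alkene. From a ring‑A enone carrying a 2‑bromoalkene side chain, close ring B by Pd‑catalysed intramolecular γ‑alkenylation of the dienolate to give the 10(14)‑exomethylene compound. Reduce this 1,1‑disubstituted alkene from the α face with Wilkinson's catalyst.
- **Step 10, the C1 equilibrium may not favour 1βH strongly.**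
  - Fallback: stop relying on thermodynamics. Preset C10 by running the aldol with enantiopure (S)‑3‑methylpent‑4‑enal. Create C1–H during C–C bond formation, using a silylene‑templated enyne [2+2+1], or a Ni(0) reductive enoate–alkyne [3+2] after cross‑metathesis with an acrylate. C1 is then controlled by the adjacent C10 centre and no reduction or epimerisation is needed.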